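The earlier runs and the new flask are simulated with made-up constants; scatter was added.

| setting | gamma | alpha | epsilon | flask |
|---|---|---|---|---|
| substrate | 0.013 M | 0.030 M | 0.020 M | 0.020 M |
| coupling partner | 0.036 M | 0.036 M | 0.072 M | 0.0360 M |
| remark | run made earlier | run made earlier | run made earlier |  |
| time |  |  |  | 20 min |

| run | time / min | product / % | substrate / % |
|---|---|---|---|
| gamma | 2.50 | 0 | 99.1 |
| gamma | 8.00 | 1.3 | 98.0 |
| gamma | 12.0 | 1.8 | 98.8 |
| gamma | 20.0 | 1.3 | 98.0 |
| alpha | 5.00 | 5.4 | 94.9 |
| alpha | 10.0 | 9.6 | 90.1 |
| alpha | 15.0 | 10.2 | 88.3 |
| alpha | 20.0 | 10.6 | 90.1 |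
| epsilon | 1.50 | 0.7 | 97.7 |
| epsilon | 4.00 | 18.7 | 82.0 |
| epsilon | 8.00 | 39.8 | 59.4 |
| epsilon | 20.0 | 44.5 | 54.9 |

(readings scatter by 0.5 percentage points)

- the numbers in the tables scatter by 0.5 percentage points (one standard deviation)
- the reaction counts as stopped when no species that holds the substrate changes by six tenths of a point or more over the second half of the time

1. which holds at 20 min: what has brought the reaction to rest, or that it has not come to rest (it is still moving / all of the substrate has reacted / the coupling partner has run out first)
2. product at 20 min, in percent of the substrate charged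

The constants to read are two times: τ, the lifetime of the coupling partner, and t_g, the e-folding time of the product at the charges. Epsilon climbs faster after its first reading than before it, so product speeds its own formation (autocatalysis). Yet epsilon ends at 54.9% substrate, with 12.4% of its coupling partner turned into product, so I take the coupling partner to fade by a first-order side loss. In epsilon, the gaps in ln w, with w = c(product)/c(substrate), to the last reading shrink by a factor 6.66:

τ = 4.00 min / ln 6.66 = 2.11 min

Integrating the rate, proportional to c(substrate)·c(coupling partner)·c(product), against the fading coupling partner raises ln w by N = τ/t_g = Q·c(substrate)·c(coupling partner), at the charges, with Q the gain constant. Gamma and alpha share a partner charge, and I take c(substrate)·w at rest as s·exp(N), with s the seed of product present when the gain begins. At rest, c(substrate)·w reads: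

gamma 1.94 × 10⁻⁴ M, alpha 0.00350 M

Q = 4730 L² mol⁻², seed s = 2.13 × 10⁻⁵ M

Flask: N = 3.40, t_g = 0.620 min, product 3.09%

The forecast says the coupling partner has run out first and 5.5%, holding that “Substrate therefore isn't what stops the reaction”; my reckoning stands lower.

The flask gives the coupling partner has run out first and 3.65%.

    substrate + coupling partner → product (k = 5.20 × 10⁻⁴ L mol⁻¹ s⁻¹)
    coupling partner → decomposed reagent (k = 0.00554 s⁻¹)
    substrate + coupling partner + product → 2 product (k = 29.8 L² mol⁻² s⁻¹)

A neighbouring flask repeats this one with 0.061 M coupling partner, which is 3.05 equiv. The same Q gives N = 5.76 and product 25.3%. The simulated neighbouring flask holds 26.1% product and 73.9% substrate at its end, with 0.016% of its coupling partner left, the limiting reagent there.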